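**Retrosynthetic overview**

1. Drimane numbering is used for the decalin (ring A = C1–C5, C10; ring B = C5–C10; C11 = ArCH2). The last C–C bond made is C11–aryl, by B-alkyl Suzuki–Miyaura coupling of the 9-BBN adduct of drima-7,9(11)-diene with a MOM-protected methyl 5-bromo-2,3,4-trihydroxybenzoate.
2. The diene comes from 11-nor-drim-7-en-9-one by Wittig methylenation.
3. Ring A is opened at C3–C4. An iron hydride transfers a hydrogen atom to a C5 isopropenyl group, the C4 radical attacks a C3 tosylhydrazone (6-exo), and sulfinate and N2 are lost in the same flask, so no activating group remains.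
4. Enabling feature: C4 is a gem-dimethyl quaternary carbon next to the ring-fusion methine C5, which is the tertiary radical an isopropenyl group gives on hydrogen atom transfer, and C3 is a plain CH2. Ring B (C5, C6, C7=C8 with its methyl, C9, C10) is the carbon pattern of (R)-carvone, with C9 as the carbonyl carbon and the carvone stereocentre as C5.
5. Ring order: ring B is bought as carvone, C10 is set by two enolate alkylations, ring A is closed in the key step, C9 is set by alpha-face hydroboration, and the arene is attached last.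

Key step: step 5

Remark: (R)-(−)-carvone, methyl 2,3,4-trihydroxybenzoate and all reagents named are taken as commercial.

**Route**

Step 1
Reactants: 1 (R)-(−)-carvone
Product: 2 (5R,6S)-2,6-dimethyl-5-(prop-1-en-2-yl)cyclohex-2-en-1-one (trans-6-methylcarvone; the minor cis epimer is carried along)
Conditions: LiN(i-Pr)2, THF, −78 °C; MeI, −78 to 0 °C
Reagents that add atoms: methyl iodide, CI
Why: Kinetic alpha'-deprotonation of the cross-conjugated enone and C-methylation of the lithium enolate (enolate alkylation) is standard for carvone; MeI should enter mainly trans to the isopropenyl group, but this centre is made planar again in step 2, so the epimer ratio does not matter.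

Step 2
Reactants: 2 trans-6-methylcarvone (both C6 epimers)
Product: 3 (5S,6S)-2,6-dimethyl-5-(prop-1-en-2-yl)-6-(prop-2-yn-1-yl)cyclohex-2-en-1-one (propargyl trans, methyl cis to isopropenyl)
Conditions: LiN(i-Pr)2, THF, −78 to 0 °C; propargyl bromide, DMPU, −78 to 25 °C
Reagents that add atoms: propargyl bromide, BrCC#C
Why: Enolate alkylation: the tetrasubstituted lithium enolate should react with the activated propargylic bromide on the face opposite the pseudoaxial isopropenyl group on the neighbouring carbon (1,2-induction), which sets the quaternary centre (future C10) with the three-carbon arm trans and the methyl cis to isopropenyl, the relation a trans-decalin needs.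

Step 3
Reactants: 3 6-methyl-6-propargylcarvone
Product: 4 3-[(1S,6S)-1,3-dimethyl-2-oxo-6-(prop-1-en-2-yl)cyclohex-3-en-1-yl]propanal
Conditions: [CpRu(MeCN)3]PF6 (3 mol%), 5,5'-bis(trifluoromethyl)-2,2'-bipyridine (3 mol%), H2O/NMP 1:4, 25 °C
Reagents that add atoms: water, O
Why: Ruthenium-catalysed anti-Markovnikov hydration of a terminal alkyne through a ruthenium vinylidene should put oxygen on the terminal carbon (future C3) and leave the isopropenyl group, the enone and both stereocentres untouched.

Step 4
Reactants: 4 keto aldehyde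
Product: 5 N'-{(E)-3-[(1S,6S)-1,3-dimethyl-2-oxo-6-(prop-1-en-2-yl)cyclohex-3-en-1-yl]propylidene}-4-methylbenzenesulfonohydrazide
Conditions: TsNHNH2 (1.05 equiv), MeOH, 25 °C
Reagents that add atoms: p-toluenesulfonyl hydrazide, Cc1ccc(cc1)S(=O)(=O)NN
Why: Hydrazone formation from an aldehyde and a sulfonyl hydrazide is fast at room temperature, whereas the conjugated ketone flanked by a quaternary carbon should not condense under these conditions.

Step 5
Reactants: 5 tosylhydrazone
Product: 8 11-nor-drim-7-en-9-one [(4aS,8aS)-2,5,5,8a-tetramethyl-4a,5,6,7,8,8a-hexahydronaphthalen-1(4H)-one], via cyclised tosylhydrazide 6 (not isolated), via alkyldiazene 7 (not isolated)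
Conditions: Fe(acac)3 (30 mol%), PhSiH3 (2.5 equiv), EtOH/THF 1:1, 0.02 M, 40 °C; then NaOAc (3 equiv), 75 °C
Reagents that add atoms: none
Why: Fe(acac)3 and PhSiH3 in ethanol should give an iron hydride that transfers a hydrogen atom to the CH2 terminus of the isopropenyl group, and the tertiary C4 radical adds to the hydrazone carbon C3; the sulfonyl-stabilised hydrazinyl radical is reduced by divalent iron and protonated to hydrazide 6, which on warming with NaOAc loses p-toluenesulfinate to give diazene 7 and then N2, leaving C3 as CH2. The closest known reaction types are the iron-mediated reductive coupling of unactivated olefins with sulfonylhydrazones (olefin hydromethylation with the formaldehyde hydrazone, and ring-closing alkene–hydrazone couplings) and the Caglioti-type collapse of N-alkyl-N'-tosylhydrazides to alkanes. Ring A is closed in the 6-exo-trig mode by a carbon radical attacking the carbon of a C=N bond, and the C3–C4 bond made is the one that creates the gem-dimethyl quaternary centre. No stereocentre of the target is created: C4 carries two methyls, the transient C3 centre is erased with the nitrogen, and the trans ring fusion follows from the C5 and C10 centres fixed in steps 1 and 2, whose trans arms can only join as a trans-decalin. The step needs hydrogen atom transfer at the 1,1-disubstituted isopropenyl alkene and not at C7=C8, which is secured because C7=C8 is trisubstituted and electron-poor as part of the enone, and it needs cyclisation to outrun reduction of the radical, which is secured by the fast unimolecular addition to the radicophilic C=N carbon held five atoms away under high dilution.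

Step 6
Reactants: 8 11-nor-drim-7-en-9-one
Product: 9 drima-7,9(11)-diene [(4aS,8aS)-2,5,5,8a-tetramethyl-1-methylidene-1,4,4a,5,6,7,8,8a-octahydronaphthalene]
Conditions: Ph3PCH3Br (3 equiv), KOt-Bu (2.8 equiv), toluene, 0 to 100 °C
Reagents that add atoms: methyltriphenylphosphonium bromide, C[P+](c1ccccc1)(c1ccccc1)c1ccccc1.[Br-]
Why: Wittig methylenation with excess ylide generated by KOt-Bu in hot toluene is the standard answer to ketones flanked by a quaternary carbon; 1,2-addition and cycloreversion should give the exocyclic cross-conjugated diene and touch no stereocentre.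

Step 7
Reactants: 10 methyl 2,3,4-trihydroxybenzoate
Product: 11 methyl 5-bromo-2,3,4-trihydroxybenzoate
Conditions: NBS (1.0 equiv), MeCN, 0 °C
Reagents that add atoms: N-bromosuccinimide, O=C1CCC(=O)N1Br
Why: Electrophilic aromatic substitution: C5 is ortho to the 4-OH, para to the 2-OH and meta to the ester, whereas the only other free position C6 is ortho to the ester and activated by the 3-OH alone, so one equivalent of NBS should brominate C5.

Step 8
Reactants: 11 methyl 5-bromo-2,3,4-trihydroxybenzoate
Product: 12 methyl 5-bromo-2,3,4-tris(methoxymethoxy)benzoate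
Conditions: NaH (3.6 equiv), MOMCl (3.6 equiv), DMF, 0 to 25 °C, argon
Reagents that add atoms: chloromethyl methyl ether, COCCl
Why: Williamson-type O-alkylation of the three phenoxides with the reactive alpha-chloro ether; NaH in DMF also deprotonates the hydrogen-bonded 2-OH, and the methyl ester should not be attacked at this temperature.

Step 9
Reactants: 9 drima-7,9(11)-diene; 12 methyl 5-bromo-2,3,4-tris(methoxymethoxy)benzoate
Product: 14 methyl 2,3,4-tris(methoxymethoxy)-5-{[(1S,4aS,8aS)-2,5,5,8a-tetramethyl-1,4,4a,5,6,7,8,8a-octahydronaphthalen-1-yl]methyl}benzoate, via B-alkyl-9-BBN adduct 13 (not isolated)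
Conditions: 9-BBN-H (0.5 M in THF, 1.2 equiv), THF, 0 to 50 °C; then H2O, 12, Pd(dppf)Cl2 (5 mol%), K3PO4 (3 equiv), DMF/THF/H2O, 60 °C
Reagents that add atoms: 9-borabicyclo[3.3.1]nonane, B1C2CCCC1CCC2 (its boron and bicycle are held only by intermediate 13; product 14 keeps one hydrogen from it, on C9)
Why: Hydroboration then B-alkyl Suzuki–Miyaura coupling: 9-BBN should place boron on the unhindered exocyclic CH2 (C11), leave the trisubstituted C7=C8 alone and deliver hydrogen to C9 from the alpha face opposite the axial C10 methyl (substrate control, giving the 9S centre), and the primary alkylborane is then transferred to the aryl bromide with K3PO4 as a base that spares the ester and the MOM ethers.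

Step 10
Reactants: 14 tris-MOM ether
Product: 15 methyl 2,3,4-trihydroxy-5-{[(1S,4aS,8aS)-2,5,5,8a-tetramethyl-1,4,4a,5,6,7,8,8a-octahydronaphthalen-1-yl]methyl}benzoate (CNP0185238.1)
Conditions: HCl (1.25 M in MeOH), 0 to 25 °C, argon
Reagents that add atoms: none
Why: Acid-catalysed acetal exchange should remove the three aryl MOM ethers in methanol, a medium in which the methyl ester can only exchange with itself, the isolated trisubstituted alkene is not protonated by dilute HCl at room temperature, and the pyrogallol is protected from autoxidation.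

**Compound list**

1 | (R)-(−)-carvone, (5R)-2-methyl-5-(prop-1-en-2-yl)cyclohex-2-en-1-one | O=C1C(C)=CC[C@@H](C(C)=C)C1 | starting material
2 | (5R,6S)-2,6-dimethyl-5-(prop-1-en-2-yl)cyclohex-2-en-1-one (trans-6-methylcarvone, major epimer) | O=C1C(C)=CC[C@@H](C(C)=C)[C@@H]1C | intermediate
3 | (5S,6S)-2,6-dimethyl-5-(prop-1-en-2-yl)-6-(prop-2-yn-1-yl)cyclohex-2-en-1-one | O=C1C(C)=CC[C@@H](C(C)=C)[C@]1(C)CC#C | intermediate
4 | 3-[(1S,6S)-1,3-dimethyl-2-oxo-6-(prop-1-en-2-yl)cyclohex-3-en-1-yl]propanal | O=C1C(C)=CC[C@@H](C(C)=C)[C@]1(C)CCC=O | intermediate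
5 | N'-{(E)-3-[(1S,6S)-1,3-dimethyl-2-oxo-6-(prop-1-en-2-yl)cyclohex-3-en-1-yl]propylidene}-4-methylbenzenesulfonohydrazide | O=C1C(C)=CC[C@@H](C(C)=C)[C@]1(C)CC/C=N/NS(=O)(=O)c2ccc(C)cc2 | intermediate
6 | 3-(2-tosylhydrazinyl)-11-nor-drim-7-en-9-one (C3 epimers, not isolated) | O=C1C(C)=CC[C@H]2C(C)(C)C(NNS(=O)(=O)c3ccc(C)cc3)CC[C@]12C | intermediate
7 | 3-diazenyl-11-nor-drim-7-en-9-one (C3 epimers, not isolated) | O=C1C(C)=CC[C@H]2C(C)(C)C(N=N)CC[C@]12C | intermediate
8 | 11-nor-drim-7-en-9-one, (4aS,8aS)-2,5,5,8a-tetramethyl-4a,5,6,7,8,8a-hexahydronaphthalen-1(4H)-one | O=C1C(C)=CC[C@H]2C(C)(C)CCC[C@]12C | intermediate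
9 | drima-7,9(11)-diene, (4aS,8aS)-2,5,5,8a-tetramethyl-1-methylidene-1,4,4a,5,6,7,8,8a-octahydronaphthalene | C=C1C(C)=CC[C@H]2C(C)(C)CCC[C@]12C | intermediate
10 | methyl 2,3,4-trihydroxybenzoate | COC(=O)c1ccc(O)c(O)c1O | starting material
11 | methyl 5-bromo-2,3,4-trihydroxybenzoate | COC(=O)c1cc(Br)c(O)c(O)c1O | intermediate
12 | methyl 5-bromo-2,3,4-tris(methoxymethoxy)benzoate | COC(=O)c1cc(Br)c(OCOC)c(OCOC)c1OCOC | intermediate
13 | 9-{[(1S,4aS,8aR)-2,5,5,8a-tetramethyl-1,4,4a,5,6,7,8,8a-octahydronaphthalen-1-yl]methyl}-9-borabicyclo[3.3.1]nonane (not isolated) | C1CCC2CCCC1B2C[C@H]3C(C)=CC[C@H]4C(C)(C)CCC[C@]34C | intermediate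
14 | methyl 2,3,4-tris(methoxymethoxy)-5-{[(1S,4aS,8aS)-2,5,5,8a-tetramethyl-1,4,4a,5,6,7,8,8a-octahydronaphthalen-1-yl]methyl}benzoate | COC(=O)c1cc(C[C@H]2C(C)=CC[C@H]3C(C)(C)CCC[C@]23C)c(OCOC)c(OCOC)c1OCOC | intermediate
15 | methyl 2,3,4-trihydroxy-5-{[(1S,4aS,8aS)-2,5,5,8a-tetramethyl-1,4,4a,5,6,7,8,8a-octahydronaphthalen-1-yl]methyl}benzoate | COC(=O)c1cc(C[C@H]2C(C)=CC[C@H]3C(C)(C)CCC[C@]23C)c(O)c(O)c1O | target

**Step count**

Total: 10 steps. Longest linear sequence: 8 steps (steps 1 to 6, 9 and 10, from (R)-carvone); steps 7 and 8 make the arene partner.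

**Steps most likely to fail**

Step 5. The tertiary radical may be reduced to an isopropyl group before it reaches C3, hydrogen atom transfer may also engage the enone, or the hydrazide may not shed sulfinate and N2 cleanly, leaving nitrogen on C3. The fallback makes the same bond with a conventional acceptor and sets out from compound 2. Alkylation of its lithium enolate (LiN(i-Pr)2, THF, −78 °C) with methyl 2-(bromomethyl)acrylate should give methyl 2-{[(1S,6S)-1,3-dimethyl-2-oxo-6-(prop-1-en-2-yl)cyclohex-3-en-1-yl]methyl}prop-2-enoate F1. Fe(acac)3 and PhSiH3 in EtOH/ethylene glycol at 60 °C should close ring A by 6-endo Giese addition of the C4 radical to the unsubstituted acrylate terminus, giving methyl 9-oxo-11-nor-drim-7-ene-2-carboxylate F2. LiOH in THF/H2O gives 9-oxo-11-nor-drim-7-ene-2-carboxylic acid F3. Photochemical hydrodecarboxylation (9-mesityl-10-methylacridinium tetrafluoroborate, PhSSPh, i-Pr2NEt, CF3CH2OH, blue light) then returns to the route at compound 8.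

Step 9. Transmetalation of the beta-branched primary alkylborane may be slow, so that protodeboronation and hydrodebromination of the aryl bromide take over. The fallback replaces the coupling by carbonyl addition and sets out from compound 9. Hydroboration with 9-BBN-H and oxidation with NaBO3·4H2O should give drimenol F4. TEMPO with PhI(OAc)2 in CH2Cl2 gives drimenal F5. Bromine–magnesium exchange on compound 12 (i-PrMgCl·LiCl, THF, −15 °C) and addition to the aldehyde gives methyl 5-{hydroxy[(1S,4aS,8aS)-2,5,5,8a-tetramethyl-1,4,4a,5,6,7,8,8a-octahydronaphthalen-1-yl]methyl}-2,3,4-tris(methoxymethoxy)benzoate F6. NaH, CS2 and MeI give its S-methyl xanthate F7. Barton–McCombie deoxygenation (Bu3SnH, AIBN, toluene, 80 °C) returns to the route at compound 14.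

Step 6. The basic ylide may deprotonate C6 (gamma to the carbonyl) faster than it adds to the carbonyl flanked by C10 and the C8 methyl, returning ketone or deconjugated enone. The fallback is a Peterson olefination and sets out from compound 8. Me3SiCH2Li with CeCl3 in THF at −78 °C should add 1,2 to give 9-hydroxy-9-[(trimethylsilyl)methyl]-11-nor-drim-7-ene F8. Syn-elimination with KH in THF at 25 °C returns to the route at compound 9.

**Further compounds**

F1 | step 5 | methyl 2-{[(1S,6S)-1,3-dimethyl-2-oxo-6-(prop-1-en-2-yl)cyclohex-3-en-1-yl]methyl}prop-2-enoate | O=C1C(C)=CC[C@@H](C(C)=C)[C@]1(C)CC(=C)C(=O)OC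
F2 | step 5 | methyl 9-oxo-11-nor-drim-7-ene-2-carboxylate (C2 epimers) | O=C1C(C)=CC[C@H]2C(C)(C)CC(C(=O)OC)C[C@]12C
F3 | step 5 | 9-oxo-11-nor-drim-7-ene-2-carboxylic acid (C2 epimers) | O=C1C(C)=CC[C@H]2C(C)(C)CC(C(=O)O)C[C@]12C
F4 | step 9 | drimenol, [(1S,4aS,8aS)-2,5,5,8a-tetramethyl-1,4,4a,5,6,7,8,8a-octahydronaphthalen-1-yl]methanol | OC[C@H]1C(C)=CC[C@H]2C(C)(C)CCC[C@]12C
F5 | step 9 | drimenal, (1S,4aS,8aS)-2,5,5,8a-tetramethyl-1,4,4a,5,6,7,8,8a-octahydronaphthalene-1-carbaldehyde | O=C[C@H]1C(C)=CC[C@H]2C(C)(C)CCC[C@]12C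
F6 | step 9 | methyl 5-{hydroxy[(1S,4aS,8aS)-2,5,5,8a-tetramethyl-1,4,4a,5,6,7,8,8a-octahydronaphthalen-1-yl]methyl}-2,3,4-tris(methoxymethoxy)benzoate (carbinol epimers) | COC(=O)c1cc(C(O)[C@H]2C(C)=CC[C@H]3C(C)(C)CCC[C@]23C)c(OCOC)c(OCOC)c1OCOC
F7 | step 9 | S-methyl xanthate of F6 | COC(=O)c1cc(C(OC(=S)SC)[C@H]2C(C)=CC[C@H]3C(C)(C)CCC[C@]23C)c(OCOC)c(OCOC)c1OCOC
F8 | step 6 | 9-hydroxy-9-[(trimethylsilyl)methyl]-11-nor-drim-7-ene (C9 epimers) | C[Si](C)(C)CC1(O)C(C)=CC[C@H]2C(C)(C)CCC[C@]12C
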